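**Structural features**

The target 19 is a single six-membered carbocycle, a cyclohexa-2,5-diene-1,4-dione, with carbonyls at C1 and C4, a hydroxyl at C2, an unbranched saturated C21 chain joined by a C–C bond at C3, a methoxyl at C5 and the only ring hydrogen at C6. It has no stereocentre and no configurational double bond, so the problem is purely regiochemical. The C2 hydroxy-enone is a vinylogous acid and the C5 methoxy-enone a vinylogous ester. The methoxyl can be lost by addition–elimination with hydroxide, amines or thiolates, and the quinone is redox-active and degrades in strong aqueous base, so the quinone stage should come late and be short. The chain makes every intermediate waxy, insoluble in water and poorly soluble in cold lower alcohols, which governs the choice of solvents. The real difficulty is to place four ring oxygens at C1, C2, C4 and C5 with the two non-carbonyl oxygens differentiated (free hydroxyl beside the chain, methyl ether beside C6–H) without a statistical step. The feature used is that the oxygens on C1 and C5 are meta across C6–H and that chain-bearing C3 is meta to both. This is the pattern of a 5-alkylresorcinol monomethyl ether, which a 3-alkylcyclobutenone and an alkoxyalkyne form in one thermal operation, leaving C2 and C4 as C–H positions ortho and para to the phenol.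

**Logic of the disconnections**

Ring atoms carry the numbering of 19 throughout.

19 is first taken back to 17. No skeletal bond is cut: the three O–acyl bonds on the C1, C2 and C4 oxygens are restored and the ring returns to the aromatic oxidation level. The reason is stability, since in 17 the C5 vinylogous ester is an ordinary aryl methyl ether and all oxidisable oxygens are masked. The forward step must remove three acyl groups and oxidise only the C1/C4 pair (through 18) without loss of the C5 methoxyl. Methanolic carbonate in air is chosen because methoxide exchange at C5 is degenerate in methanol.

The C2–O bond is cut next, giving 16. This removes the one oxygen that the ring-forming step cannot supply and leaves a quinone whose only C–H positions are C2 and C6. The forward step must add an oxygen nucleophile at C2 and not at C6. The C5 methoxyl is relied on for this: it donates through C6 into the C1 carbonyl, so C2, the β-carbon of the cross-conjugated C4 carbonyl, remains the electrophilic site.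

Cutting the C4–O bond turns 16 into 15. The gain is an arene with only two oxygens, already differentiated as hydroxyl (C1) and methyl ether (C5). The forward oxidation must go para to the hydroxyl (C4, free but flanked by chain and methoxyl) and not to the ortho positions C2 and C6.

15 is divided into 7 and 10 by cutting C1–C6 and C4–C5; the C1–C2 bond is broken and re-made on the way forward. C1, C2, C3 and C4 are the carbonyl carbon, the methylene, the chain-bearing carbon and the vinylic CH of 7, and C5 and C6 are the two carbons of 10. The atom map was checked against the substitution pattern of 15 and is consistent. The cut delivers the whole meta relationship in one operation from a four-carbon and a two-carbon piece, with the two oxygens arriving in different forms. The forward step needs one regiochemical event, the orientation in which 11 takes up 10; the later intermediates 12, 13 and 14 follow without choice.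

The four-membered ring of 7 is cut at the C(carbonyl)–CH and CH2–C(chain) bonds, the two bonds of a ketene–alkyne cycloaddition. An unactivated alkyne needs an electrophilic ketene, so the two-carbon partner is 5, released from 4; the chlorines are carried in 6 and removed afterwards. This reduces 7 to the linear alkyne 3. The cycloaddition must place the chain on the ring carbon remote from the carbonyl, and the reduction must not open or isomerise the strained enone.

The triple bond of 3 is cut at its terminal carbon, leading to 2 and, by oxidation-level adjustment, to 1. The cut is placed so that the chain plus ring carbon C3 equal the even carbon count of 1, a commodity; odd-chain halides and acids of this length are not. The added carbon becomes C4. The homologation must tolerate an enolisable aliphatic aldehyde.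

10 is traced to 8 by re-adding the elements of methanol and hydrogen chloride; no C–C bond is involved. The forward double elimination needs excess strong base. The product is held as 9 until the quench because free 10 is volatile, and it is used at once in solution.

**Other disconnections considered**

Alternative 1: The cut is ring bond C3–C4, made by an aldol between an ester-flanked methylene and the chain-bearing ketone of an open-chain polyketide; C4 then carries an ester carbon that is absent from 19.
- Forward key step: methanolysis of 6-(2,4-dioxopentacosyl)-2,2-dimethyl-4H-1,3-dioxin-4-one A1 on heating would release methyl 3,5,7-trioxooctacosanoate A2 through an acylketene. A mild carbonate base would then close the ring, and dehydration with enolisation would give methyl 6-henicosyl-2,4-dihydroxybenzoate A3.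
- In favour: conditions are near neutral, and only one six-membered aldol mode leads to an arene, so the chain position is unambiguous. The two phenols of A3 are distinguished by chelation of one to the ester, so mono-methylation would not be statistical.
- Against: A1 needs several steps of C-acylation on base-sensitive polycarbonyl intermediates. The ester must later be excised by saponification and decarboxylation. Methylation and decarboxylation of A3 only arrive at 15, after which the same three oxidation-level steps are still required.
- Comparison: on regiocontrol of chain and oxygens the two plans are equal. On handling, Alternative 1 is better, since it avoids a volatile alkyne and ketenes in a closed vessel. Mechanistically, enolate chemistry on a tetracarbonyl chain has competing cyclisation modes (pyranone formation), whereas the chosen cascade has a single regiochemical event. On step economy the chosen plan is better by about four steps.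

Alternative 2: The cuts are C1–C6 and C2–C3; C1 and C2 would come from an oxalic diester and C3–C6 from pentacosane-2,3-dione A4.
- Forward key step: an alkoxide base would deprotonate A4 at its methyl and methylene carbons, and two Claisen acylations, the second intramolecular, would close the ring as the dianion of 3-henicosyl-2,5-dihydroxycyclohexa-2,5-diene-1,4-dione A5.
- In favour: the whole tetraoxygenated ring with its chain is formed in one operation at the correct oxidation level, with no redox steps or protecting groups. Only one O-methylation would remain.
- Against: vicinal diketones self-condense under alkoxide, which competes with the crossed acylation. The C2 and C5 hydroxyls of A5 emerge as two vinylogous acids of the same kind, so the methyl group must be placed on C5 by a selective mono-etherification that rests only on the steric difference between the two sites. Over-methylation and etherification at C2 are the foreseeable losses.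
- Comparison: on step economy Alternative 2 is clearly better (about four to five steps against nine), and A5 is structurally closer to 19 than any intermediate of the chosen plan. On differentiation of the oxygens the chosen plan is better, because the methyl ether is built in by 10. Mechanistically, two consecutive Claisen condensations on a base-labile substrate are judged less secure than the thermal cascade.

Alternative 3: The cut is C4–C5, with C4 a ketene carbon produced by opening a four-membered ring and C5 the methoxy-bearing carbon of a vinyl substituent.
- Forward key step: thermolysis of rac-2-henicosyl-4-hydroxy-4-[(E)-2-methoxyethenyl]-3-(propan-2-yloxy)cyclobut-2-en-1-one A6 would open the ring (4π) to a dienylketene. This would close by 6π electrocyclisation and tautomerise to 3-henicosyl-5-methoxy-2-(propan-2-yloxy)benzene-1,4-diol A7.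
- In favour: all four oxygens and the chain are fixed by the order in which two organometallic reagents are added to a squaric ester. No late regioselective oxygenation is needed, and the C2 and C5 oxygens carry different alkyl groups. From A7 only oxidation and removal of the isopropyl group remain.
- Against: it needs a C21 organometallic from an odd-chain halide that is not a bulk chemical, a 2-methoxyvinyl organolithium, and two cryogenic additions with regioselective 1,2-addition. The final step must remove isopropyl selectively beside methyl on a sensitive quinone or hydroquinone.
- Comparison: on certainty of the oxygenation pattern Alternative 3 is better, since the chosen plan depends on two electronically directed oxidations. Mechanistically the two are equal (the same family of 4π-opening and 6π-closure events). In step count Alternative 3 is somewhat better (about six steps). In availability of the chain source and in ease of handling the chosen plan is better.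

Key step: step 6

Remark on the chemistry: 19 is taken as the 2-hydroxy-1,4-quinone tautomer with an unbranched C21 chain; it has no stereocentre, and the chiral compounds 12, F2, F5 and A6 are racemates of which one enantiomer is drawn.

**Route**

Step 1
Reactants: 1 docosan-1-ol
Product: 2 docosanal
Conditions: TEMPO (cat.), PhI(OAc)2, CH2Cl2, rt
Reagents that add atoms: none
Why: Oxoammonium-mediated (TEMPO/hypervalent iodine) oxidation of a primary alcohol stops at the aldehyde in the absence of water, runs at room temperature where the waxy alcohol is soluble, and avoids cryogenic or chromium conditions.

Step 2
Reactants: 2 docosanal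
Product: 3 tricos-1-yne
Conditions: MeC(O)C(N2)P(O)(OMe)2, K2CO3, MeOH/THF, 0 °C → rt
Reagents that add atoms: dimethyl (1-diazo-2-oxopropyl)phosphonate (Ohira–Bestmann reagent), COP(=O)(OC)C(=[N+]=[N-])C(C)=O
Why: Seyferth–Gilbert homologation in the Ohira–Bestmann variant: methanolysis of the acetyl group frees the diazomethylphosphonate anion, which olefinates the aldehyde, and loss of N2 with 1,2-hydride shift gives the terminal alkyne; the carbonate base is mild enough for an enolisable aldehyde, and THF keeps the long-chain substrate in solution.

Step 3
Reactants: 3 tricos-1-yne; 4 trichloroacetyl chloride
Product: 6 4,4-dichloro-3-henicosylcyclobut-2-en-1-one, via dichloroketene 5 (not isolated)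
Conditions: Zn(Cu), Et2O/DME, 4 added over 1 h, rt
Reagents that add atoms: none
Why: Zinc dechlorinates 4 to the strongly electrophilic ketene 5, which undergoes thermal [2+2] cycloaddition with the alkyne; the unsubstituted alkyne carbon bonds to the ketene carbonyl carbon, so the chain ends on the ring carbon remote from the carbonyl, and slow addition keeps ketene self-condensation down.

Step 4
Reactants: 6 4,4-dichloro-3-henicosylcyclobut-2-en-1-one
Product: 7 3-henicosylcyclobut-2-en-1-one
Conditions: Zn, AcOH, TMEDA, EtOH/THF, 0 °C → rt
Reagents that add atoms: none
Why: Zinc reduction of an α,α-dichloro ketone removes both chlorines through zinc enolates that are protonated by acetic acid; the amine buffer complexes the zinc salts and prevents acid-promoted opening of the strained enone.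

Step 5
Reactants: 8 2-chloro-1,1-dimethoxyethane
Product: 10 methoxyethyne, via sodium methoxyacetylide 9 (not isolated)
Conditions: NaNH2 (3 equiv), liq. NH3, −33 °C; then cold aq. NaCl, product distilled into cold toluene
Reagents that add atoms: none
Why: Double β-elimination (loss of methanol, then of hydrogen chloride) by sodium amide; the third equivalent stores the product as the acetylide 9 until the aqueous quench, and the low-boiling, flammable alkyne is collected directly as a cold toluene solution for immediate use, so it is never handled neat or stored.

Step 6
Reactants: 7 3-henicosylcyclobut-2-en-1-one; 10 methoxyethyne
Product: 15 3-henicosyl-5-methoxyphenol, via vinylketene 11 (not isolated), via 4-vinylcyclobutenone 12 (not isolated), via dienylketene 13 (not isolated), via cyclohexa-2,4-dienone 14 (not isolated)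
Conditions: 10 (3 equiv), toluene, sealed tube, 80 °C
Reagents that add atoms: none
Why: This is a Danheiser benzannulation of a cyclobutenone with an alkoxyalkyne, a cascade of four pericyclic steps in one flask. On heating, 7 opens reversibly by 4π electrocyclic cleavage of the C(=O)–CH2 bond to the vinylketene 11. The ketene C=C of 11 adds to 10 in a [2+2] cycloaddition in which the unsubstituted alkyne carbon bonds to the ketene carbonyl carbon (C1–C6) and the methoxy-bearing carbon to the ketene α-carbon (C4–C5), giving 12. A second reversible 4π opening of 12 gives the dienylketene, and only the rotamer with the alkenyl arm turned towards the ketene (13) can react further. The six-membered ring closes by thermal disrotatory 6π electrocyclisation of 13, the ketene carbon bonding to the terminal CH2 (re-forming C1–C2), and 14 tautomerises irreversibly to the phenol, which drives the sequence. No stereocentre is created in 15; the one stereocentre of 12 is transient and is erased on ring opening. The only selectivity needed is the orientation of the [2+2] step, secured by the polarisation of the alkoxyalkyne (oxygen donation makes the CH terminus nucleophilic) matched with the electrophilic central carbon of the ketene; the 3-alkyl group of 7 is a spectator that ends meta to both oxygens. An excess of 10 in a closed vessel keeps capture of 11 faster than its dimerisation or its acylation of the product phenol.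

Step 7
Reactants: 15 3-henicosyl-5-methoxyphenol
Product: 16 2-henicosyl-6-methoxycyclohexa-2,5-diene-1,4-dione
Conditions: (KSO3)2NO, KH2PO4, MeN(C8H17)3Cl (cat.), CH2Cl2/H2O, rt
Reagents that add atoms: potassium nitrosodisulfonate (Fremy's salt), [K+].[K+].[O]N(S(=O)(=O)[O-])S(=O)(=O)[O-]
Why: Teuber oxidation: one nitroxide radical abstracts the phenolic hydrogen, a second couples at the free para carbon (C4) of the phenoxyl radical, and loss of imidodisulfonate leaves the p-quinone; para-unsubstituted phenols react at the para position, and the phase-transfer catalyst brings the water-soluble oxidant to the lipophilic substrate under buffered, near-neutral conditions that spare the new vinylogous ester.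

Step 8
Reactants: 16 2-henicosyl-6-methoxycyclohexa-2,5-diene-1,4-dione
Product: 17 3-henicosyl-5-methoxybenzene-1,2,4-triyl triacetate
Conditions: Ac2O, BF3·OEt2, 40 °C
Reagents that add atoms: acetic anhydride, CC(=O)OC(C)=O
Why: Thiele–Winter acetoxylation: the Lewis-acid-activated quinone takes up acetate in conjugate fashion, and the resulting hydroquinone is acetylated on all three oxygens; the methoxyl deactivates its own double bond and the carbonyl conjugated with it, so acetate should enter at the ring CH next to the chain (C2 of 19), the position across the ring from the methoxyl as is usual for methoxyquinones, and the product is a stable arene in which the methoxyl is a plain aryl ether.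

Step 9
Reactants: 17 3-henicosyl-5-methoxybenzene-1,2,4-triyl triacetate
Product: 19 3-henicosyl-2-hydroxy-5-methoxycyclohexa-2,5-diene-1,4-dione, via benzenetriol 18 (not isolated)
Conditions: K2CO3, MeOH/THF, air, rt; then 1 M HCl
Reagents that add atoms: none
Why: Carbonate-mediated methanolysis of the three aryl acetates frees the electron-rich triol 18, whose para-dihydroxy pair is autoxidised by air in the basic medium to the hydroxyquinone, held as its stabilised anion until acidification; in methanol any methoxide exchange at the vinylogous ester is degenerate, so the C5 methoxyl is retained.

**Compound list**

1 | docosan-1-ol | CCCCCCCCCCCCCCCCCCCCCCO | starting material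
2 | docosanal | CCCCCCCCCCCCCCCCCCCCCC=O | intermediate
3 | tricos-1-yne | CCCCCCCCCCCCCCCCCCCCCC#C | intermediate
4 | trichloroacetyl chloride | ClC(Cl)(Cl)C(Cl)=O | starting material
5 | dichloroketene (not isolated) | ClC(Cl)=C=O | intermediate
6 | 4,4-dichloro-3-henicosylcyclobut-2-en-1-one | CCCCCCCCCCCCCCCCCCCCCC1=CC(=O)C1(Cl)Cl | intermediate
7 | 3-henicosylcyclobut-2-en-1-one | CCCCCCCCCCCCCCCCCCCCCC1=CC(=O)C1 | intermediate
8 | 2-chloro-1,1-dimethoxyethane | COC(CCl)OC | starting material
9 | sodium methoxyacetylide (not isolated) | [Na+].[C-]#COC | intermediate
10 | methoxyethyne | COC#C | intermediate
11 | 3-henicosylbuta-1,3-dien-1-one (vinylketene, not isolated) | CCCCCCCCCCCCCCCCCCCCCC(=C)C=C=O | intermediate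
12 | rac-3-methoxy-4-(tricos-1-en-2-yl)cyclobut-2-en-1-one (not isolated; one enantiomer drawn) | CCCCCCCCCCCCCCCCCCCCCC(=C)[C@@H]1C(OC)=CC1=O | intermediate
13 | (3E)-5-henicosyl-3-methoxyhexa-1,3,5-trien-1-one (dienylketene, not isolated) | CCCCCCCCCCCCCCCCCCCCCC(=C)/C=C(/OC)C=C=O | intermediate
14 | 5-henicosyl-3-methoxycyclohexa-2,4-dien-1-one (not isolated) | CCCCCCCCCCCCCCCCCCCCCC1=CC(OC)=CC(=O)C1 | intermediate
15 | 3-henicosyl-5-methoxyphenol | CCCCCCCCCCCCCCCCCCCCCc1cc(O)cc(OC)c1 | intermediate
16 | 2-henicosyl-6-methoxycyclohexa-2,5-diene-1,4-dione | CCCCCCCCCCCCCCCCCCCCCC1=CC(=O)C=C(OC)C1=O | intermediate
17 | 3-henicosyl-5-methoxybenzene-1,2,4-triyl triacetate | CCCCCCCCCCCCCCCCCCCCCc1c(OC(C)=O)c(OC(C)=O)cc(OC)c1OC(C)=O | intermediate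
18 | 3-henicosyl-5-methoxybenzene-1,2,4-triol (not isolated) | CCCCCCCCCCCCCCCCCCCCCc1c(O)c(O)cc(OC)c1O | intermediate
19 | 3-henicosyl-2-hydroxy-5-methoxycyclohexa-2,5-diene-1,4-dione | CCCCCCCCCCCCCCCCCCCCCC1=C(O)C(=O)C=C(OC)C1=O | target

**Step count and least certain steps**

Total step count: 9. Longest linear sequence: 8 steps (1 → 2 → 3 → 6 → 7 → 15 → 16 → 17 → 19, that is steps 1, 2, 3, 4, 6, 7, 8 and 9); step 5 is a one-step side branch.

Step 6 (key step). The most likely failure is depletion of the alkyne: 10 is low-boiling and can escape into the headspace or oligomerise at the reaction temperature. Once its concentration falls, the vinylketene 11 is consumed by dimerisation or by acylating the phenol already formed, so conversion to 15 stalls. The long chain does not affect the pericyclic events.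

The fallback sets out from 2 and comes back at 15, building the ring by ionic annulation instead of the pericyclic cascade.
- Wittig olefination of 2 with Ph3P=CHC(O)CH3 (toluene, reflux) should give (3E)-pentacos-3-en-2-one F1.
- Michael addition of dimethyl malonate followed by Claisen ring closure (NaOMe, MeOH, reflux) should give methyl trans-6-henicosyl-2,4-dioxocyclohexane-1-carboxylate F2 as its sodium enolate.
- F2 would be saponified and decarboxylated without isolation (aq. NaOH, then HCl, heat) to 5-henicosylcyclohexane-1,3-dione F3.
- Iodine in methanol at reflux should aromatise F3 with etherification of both oxygens to 1-henicosyl-3,5-dimethoxybenzene F4.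
- NaSEt in hot DMF should remove one methyl group only, because the phenoxide formed is deactivated towards a second demethylation, giving 15.

This costs four to five operations from 2 against four in the main route and gives up the built-in differentiation of the oxygens.

Step 8. What may go wrong is slow or misdirected conjugate addition: the quinone carries two donor substituents and both its free positions are flanked. Acetoxylation could therefore stall, or take place at the CH next to the methoxyl, and prolonged exposure to the Lewis acid could erode the vinylogous ester.

The fallback sets out from 16 and comes back at 19, introducing the oxygen as a peroxide nucleophile and rearranging an epoxide instead of passing through the arene.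
- Weitz–Scheffer epoxidation of 16 (tBuOOH, DBU, CH2Cl2, 0 °C) should place the oxygen on the chain-bearing double bond, the peroxide anion attacking the same CH as acetate would, to give rac-(1R,6S)-1-henicosyl-3-methoxy-7-oxabicyclo[4.1.0]hept-3-ene-2,5-dione F5.
- Brief treatment of F5 with cold concentrated H2SO4 and quenching on ice should isomerise the oxirane, by cleavage of the C–O bond at the chain-bearing carbon and loss of the proton from the other oxirane carbon, to 19 directly.

This bypasses 17 and 18 at the price of exposing the vinylogous ester to strong acid.

Step 3. What may go wrong is that polymerisation of the ketene 5 outruns its cycloaddition, because the waxy alkyne cannot be used at high concentration in ether; zinc chloride can also promote decomposition of the sensitive dichloro enone during the long reaction time.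

The fallback sets out from 3 and comes back at 7, replacing the ketene by a keteniminium ion and removing the need for step 4.
- N,N-Dimethylacetamide, Tf2O and 2,4,6-collidine in ClCH2CH2Cl at reflux generate the N,N-dimethylketeniminium triflate, which should add to 3 with the same orientation to give N-(3-henicosylcyclobut-2-en-1-ylidene)-N-methylmethanaminium trifluoromethanesulfonate F6.
- Hydrolysis of F6 with aq. NaHCO3 should give 7.

**Further compounds**

F1 | step 6 | (3E)-pentacos-3-en-2-one | CC(=O)/C=C/CCCCCCCCCCCCCCCCCCCCC
F2 | step 6 | methyl trans-6-henicosyl-2,4-dioxocyclohexane-1-carboxylate (racemate, one enantiomer drawn) | CCCCCCCCCCCCCCCCCCCCC[C@@H]1CC(=O)CC(=O)[C@H]1C(=O)OC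
F3 | step 6 | 5-henicosylcyclohexane-1,3-dione | CCCCCCCCCCCCCCCCCCCCCC1CC(=O)CC(=O)C1
F4 | step 6 | 1-henicosyl-3,5-dimethoxybenzene | CCCCCCCCCCCCCCCCCCCCCc1cc(OC)cc(OC)c1
F5 | step 8 | rac-(1R,6S)-1-henicosyl-3-methoxy-7-oxabicyclo[4.1.0]hept-3-ene-2,5-dione | CCCCCCCCCCCCCCCCCCCCC[C@@]12O[C@@H]1C(=O)C=C(OC)C2=O
F6 | step 3 | N-(3-henicosylcyclobut-2-en-1-ylidene)-N-methylmethanaminium trifluoromethanesulfonate | CCCCCCCCCCCCCCCCCCCCCC1=CC(=[N+](C)C)C1.[O-]S(=O)(=O)C(F)(F)F
A1 | alternative 1 | 6-(2,4-dioxopentacosyl)-2,2-dimethyl-4H-1,3-dioxin-4-one | CCCCCCCCCCCCCCCCCCCCCC(=O)CC(=O)CC1=CC(=O)OC(C)(C)O1
A2 | alternative 1 | methyl 3,5,7-trioxooctacosanoate | COC(=O)CC(=O)CC(=O)CC(=O)CCCCCCCCCCCCCCCCCCCCC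
A3 | alternative 1 | methyl 6-henicosyl-2,4-dihydroxybenzoate | CCCCCCCCCCCCCCCCCCCCCc1cc(O)cc(O)c1C(=O)OC
A4 | alternative 2 | pentacosane-2,3-dione | CCCCCCCCCCCCCCCCCCCCCCC(=O)C(C)=O
A5 | alternative 2 | 3-henicosyl-2,5-dihydroxycyclohexa-2,5-diene-1,4-dione | CCCCCCCCCCCCCCCCCCCCCC1=C(O)C(=O)C=C(O)C1=O
A6 | alternative 3 | rac-2-henicosyl-4-hydroxy-4-[(E)-2-methoxyethenyl]-3-(propan-2-yloxy)cyclobut-2-en-1-one (one enantiomer drawn) | CCCCCCCCCCCCCCCCCCCCCC1=C(OC(C)C)[C@@](O)(/C=C/OC)C1=O
A7 | alternative 3 | 3-henicosyl-5-methoxy-2-(propan-2-yloxy)benzene-1,4-diol | CCCCCCCCCCCCCCCCCCCCCc1c(OC(C)C)c(O)cc(OC)c1O
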